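**Retrosynthetic overview**

1. The acetate is put on last. The (E)-enyne comes from a terminal alkene by cross-metathesis with crotonaldehyde and a Colvin alkyne synthesis. C12–Br and then C10–Cl come from an anti-1,3-diol by two SN2 inversions (C12–OH axial, C10–OH equatorial).
2. The anti-diol comes from a 5-hydroxyoxan-3-one by hydroxyl-directed reduction. The oxan-3-one is equilibrated at C9, so both C9 epimers merge into the 2,6-cis isomer.
3. Key disconnection C10–C11: the oxane is closed by ring-closing metathesis between the methylenated carbonyl carbon C10 of a temporary oxolan-2-one and the C11 vinyl group. Acid then opens the oxolane to the C10 ketone and the C7 hydroxyl.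
4. Enabling feature: the C7 oxygen and C10 are 1,4-related (O–C7–C8–C9–C10), so a γ-lactone can carry C6–C10 with C10 at the carboxyl level. C11 is the lone CH2 between the halogen-bearing C10 and C12, which makes it the natural seam.
5. The ether O–C9 is made by rhodium carbenoid O–H insertion of a diazo lactone (C7 from (S)-5-(hydroxymethyl)oxolan-2-one, C6 by allylboration and Appel inversion) into (3S,4S)-4-(methoxymethoxy)hex-5-en-3-ol (C12 and C13 by alkoxyallylboration). Ring order: oxolanone from the start, oxane in step 7, oxolane opened in the same step.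

Key step: step 7

Remark: positions are cited by the target chain C1 (alkyne CH) to C15 (ethyl CH3), with the ring oxygen linking C9 and C13; compound 8 and the two isopinocampheylborane reagents are assumed to be purchasable.

**Step 1**
Reactants: 1 (5S)-5-(hydroxymethyl)oxolan-2-one
Product: 3 (5S)-5-[(1S)-1-hydroxybut-3-en-1-yl]oxolan-2-one, via lactone aldehyde 2 (not isolated)
Conditions: (COCl)2, DMSO, CH2Cl2, −78 °C; Et3N; crude aldehyde, then B-allyldiisopinocampheylborane [from (+)-α-pinene], Et2O, −78 °C; NaBO3·4H2O, THF/H2O, rt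
Reagents that add atoms: B-allyldiisopinocampheylborane from (+)-α-pinene, C=CCB([C@@H]1C[C@@H]2C[C@H]([C@H]1C)C2(C)C)[C@@H]1C[C@@H]2C[C@H]([C@H]1C)C2(C)C
Why: Swern oxidation gives the labile α-oxygenated aldehyde, which is trapped at once in a Brown allylboration whose chair Zimmerman–Traxler transition state under control of the isopinocampheyl groups should deliver allyl to the si face and set C6 as the (S)-carbinol syn to the C7 oxygen, while the perborate work-up spares the lactone.

**Step 2**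
Reactants: 3 (5S)-5-[(1S)-1-hydroxybut-3-en-1-yl]oxolan-2-one
Product: 4 (5S)-5-[(1R)-1-chlorobut-3-en-1-yl]oxolan-2-one
Conditions: PPh3, CCl4, 60 °C
Reagents that add atoms: tetrachloromethane, ClC(Cl)(Cl)Cl
Why: Appel reaction, in which chloride displaces the alkoxyphosphonium group by SN2, so C6 is inverted from (S)-OH to (R)-Cl and the anti chlorine/oxygen relationship of the target is set.

**Step 3**
Reactants: 4 (5S)-5-[(1R)-1-chlorobut-3-en-1-yl]oxolan-2-one
Product: 6 (5S)-5-[(1R)-1-chlorobut-3-en-1-yl]-3-diazooxolan-2-one, via trifluoroacetyl lactone 5 (not isolated)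
Conditions: LiN(SiMe3)2, THF, −78 °C; CF3CO2CH2CF3; 5% HCl work-up; then MsN3, Et3N, H2O (1 equiv), MeCN, rt
Reagents that add atoms: methanesulfonyl azide, CS(=O)(=O)N=[N+]=[N-]
Why: Detrifluoroacetylative diazo transfer (Regitz type), in which Claisen trifluoroacetylation activates the lactone α-carbon (C9) for transfer of N2 and the trifluoroacetyl group leaves as the N-sulfonyl amide; no stereocenter is touched.

**Step 4**
Reactants: 7 propanal; 8 3-(methoxymethoxy)prop-1-ene
Product: 10 (3S,4S)-4-(methoxymethoxy)hex-5-en-3-ol, via alkoxyallylborane 9 (not isolated)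
Conditions: 8, sec-BuLi, THF, −78 °C; (Ipc)2BOMe [from (−)-α-pinene]; BF3·OEt2; 7, −78 °C; then 3 M NaOH, 30% H2O2, 0 °C to rt
Reagents that add atoms: none
Why: Brown (Z)-γ-alkoxyallylboration, in which the Z geometry of the lithiated allyl ether is kept on boron and translated by the chair Zimmerman–Traxler transition state into the syn 3,4-relationship, while the isopinocampheyl groups direct attack to the re face of propanal, so C13 (S) and C12 (S) are set together.

**Step 5**
Reactants: 10 (3S,4S)-4-(methoxymethoxy)hex-5-en-3-ol; 6 (5S)-5-[(1R)-1-chlorobut-3-en-1-yl]-3-diazooxolan-2-one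
Product: 11 (5S)-5-[(1R)-1-chlorobut-3-en-1-yl]-3-{[(3S,4S)-4-(methoxymethoxy)hex-5-en-3-yl]oxy}oxolan-2-one (both C3 epimers)
Conditions: Rh2(OAc)4 (1 mol %), CH2Cl2, rt, slow addition of 6 (1.3 equiv) to 10
Reagents that add atoms: none
Why: Rhodium carbenoid O–H insertion (oxonium ylide, then proton shift) forms the hindered secondary–secondary ether O–C9 under neutral conditions; C9 is accepted as both epimers because it is equilibrated in step 8.

**Step 6**
Reactants: 11 (5S)-5-[(1R)-1-chlorobut-3-en-1-yl]-3-{[(3S,4S)-4-(methoxymethoxy)hex-5-en-3-yl]oxy}oxolan-2-one (both C3 epimers)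
Product: 12 (5S)-5-[(1R)-1-chlorobut-3-en-1-yl]-3-{[(3S,4S)-4-(methoxymethoxy)hex-5-en-3-yl]oxy}-2-methylideneoxolane (both C3 epimers)
Conditions: Cp2TiMe2 (2.5 equiv), toluene, 70 °C, dark; filtration through basic alumina
Reagents that add atoms: dimethyltitanocene Cp2TiMe2, C[Ti](C)(C1C=CC=C1)C1C=CC=C1
Why: Petasis methylenation, in which thermally formed Cp2Ti=CH2 adds to the lactone carbonyl and cycloreverts to the exocyclic enol ether, and being non-basic it should leave the chloride, the acetal and the olefins untouched.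

**Step 7**
Reactants: 12 (5S)-5-[(1R)-1-chlorobut-3-en-1-yl]-3-{[(3S,4S)-4-(methoxymethoxy)hex-5-en-3-yl]oxy}-2-methylideneoxolane (both C3 epimers)
Product: 14 (5S,6S)-2-[(2S,3R)-3-chloro-2-hydroxyhex-5-en-1-yl]-6-ethyl-5-(methoxymethoxy)oxan-3-one (both C2 epimers), via bicyclic enol ether 13 (not isolated)
Conditions: second-generation Grubbs catalyst RuCl2(=CHPh)(H2IMes)(PCy3) (5 mol %), 1,4-benzoquinone (10 mol %), toluene (5 mM), 70 °C; then 0.5 M HCl, THF, 0 °C to rt
Reagents that add atoms: water, O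
Why: The ruthenium benzylidene should initiate at the monosubstituted C11 vinyl group of 12, the new alkylidene adds intramolecularly across the 1,1-disubstituted exocyclic enol ether C10=CH2 (ruthenacyclobutane, Chauvin mechanism) and cycloreversion releases ethene and the C10=C11 bond of 13; dilute acid then protonates C11, water adds to the oxygen-stabilized C10 cation and the hemiketal opens to the C10 ketone and the C7 hydroxyl. The closest known reaction type is ring-closing metathesis of enol ethers made by methylenation of esters or lactones with a pendant olefin, giving six-membered cyclic enol ethers, followed by ordinary enol ether hydrolysis. The oxane ring (O–C9–C10–C11–C12–C13) is closed as a six-membered ring by metathesis between C10 and C11, fused for the moment to the oxolane through C9–C10. No stereocenter is created, because C10 becomes trigonal and C11 a CH2 group; C6, C7, C12 and C13 are carried unchanged, and both C9 epimers can cyclize because the fusion carbon C10 is sp2, the choice at C9 being made in step 8. The step needs chemoselectivity among three olefins, which the substrate secures: the butenyl olefin could reach C10 only through a bridgehead olefin of an 8-oxabicyclo[3.2.1]octene and C11 only through a ten-membered ring, so the six-membered closure is the only productive cyclization at high dilution. The acid is kept dilute and cold so that the methoxymethyl ether and the allylic C12–O bond of 13 are not ionized.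

**Step 8**
Reactants: 14 (5S,6S)-2-[(2S,3R)-3-chloro-2-hydroxyhex-5-en-1-yl]-6-ethyl-5-(methoxymethoxy)oxan-3-one (both C2 epimers)
Product: 16 (2R,5S,6S)-2-{(2S,3R)-2-[(tert-butyldimethylsilyl)oxy]-3-chlorohex-5-en-1-yl}-6-ethyl-5-(methoxymethoxy)oxan-3-one, via silyl ether epimer mixture 15 (not isolated)
Conditions: TBSCl, imidazole, DMF, rt; then DBU (0.5 equiv), rt
Reagents that add atoms: tert-butyldimethylsilyl chloride, CC(C)(C)[Si](C)(C)Cl
Why: Silylation masks the C7 hydroxyl (which would otherwise close an epoxide onto C6–Cl under base), and amidine-mediated enolization then equilibrates the α-alkoxy ketone at C9 toward the 2,6-cis oxanone with the C9 side chain and the C13 ethyl group both equatorial, so both C9 epimers should converge on (9R).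

**Step 9**
Reactants: 16 (2R,5S,6S)-2-{(2S,3R)-2-[(tert-butyldimethylsilyl)oxy]-3-chlorohex-5-en-1-yl}-6-ethyl-5-(methoxymethoxy)oxan-3-one
Product: 17 (2R,5S,6S)-2-{(2S,3R)-2-[(tert-butyldimethylsilyl)oxy]-3-chlorohex-5-en-1-yl}-6-ethyl-5-hydroxyoxan-3-one
Conditions: Me2BBr, CH2Cl2, −78 °C; then sat. NaHCO3
Reagents that add atoms: none
Why: Dimethylboron bromide cleaves the methoxymethyl acetal at low temperature through the O-boryl oxonium and bromomethyl ether pathway without touching the silyl ether, the chloride or the ketone, and frees the axial C12 hydroxyl that directs step 10.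

**Step 10**
Reactants: 17 (2R,5S,6S)-2-{(2S,3R)-2-[(tert-butyldimethylsilyl)oxy]-3-chlorohex-5-en-1-yl}-6-ethyl-5-hydroxyoxan-3-one
Product: 18 (2R,3S,5S,6S)-2-{(2S,3R)-2-[(tert-butyldimethylsilyl)oxy]-3-chlorohex-5-en-1-yl}-6-ethyloxane-3,5-diol
Conditions: Me4NBH(OAc)3, MeCN/AcOH (1:1), −30 °C
Reagents that add atoms: none
Why: Evans–Saksena reduction, in which the acetoxyborohydride exchanges onto the axial C12 hydroxyl and delivers hydride intramolecularly to the same (lower) face of the C10 carbonyl, which should give the anti-1,3-diol with the C10 hydroxyl equatorial and trans to the C9 side chain.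

**Step 11**
Reactants: 18 (2R,3S,5S,6S)-2-{(2S,3R)-2-[(tert-butyldimethylsilyl)oxy]-3-chlorohex-5-en-1-yl}-6-ethyloxane-3,5-diol
Product: 19 (2S,3S,5S,6R)-6-{(2S,3R)-2-[(tert-butyldimethylsilyl)oxy]-3-chlorohex-5-en-1-yl}-2-ethyl-5-[(triethylsilyl)oxy]oxan-3-ol
Conditions: TESCl (1.05 equiv), imidazole, CH2Cl2, −40 °C
Reagents that add atoms: chlorotriethylsilane, CC[Si](Cl)(CC)CC
Why: Regioselective silylation, since the equatorial C10 hydroxyl is more accessible than the axial C12 hydroxyl and should react first with one equivalent of the silyl chloride at low temperature, which leaves C12–OH free for the first halogenation.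

**Step 12**
Reactants: 19 (2S,3S,5S,6R)-6-{(2S,3R)-2-[(tert-butyldimethylsilyl)oxy]-3-chlorohex-5-en-1-yl}-2-ethyl-5-[(triethylsilyl)oxy]oxan-3-ol
Product: 20 {[(2R,3S,5R,6S)-5-bromo-2-{(2S,3R)-2-[(tert-butyldimethylsilyl)oxy]-3-chlorohex-5-en-1-yl}-6-ethyloxan-3-yl]oxy}triethylsilane
Conditions: CBr4, (n-Oct)3P, 1-methylcyclohexene, toluene, 70 °C
Reagents that add atoms: tetrabromomethane, BrC(Br)(Br)Br
Why: Appel-type bromination, in which bromide displaces the axial alkoxyphosphonium group at C12 from the upper face (no syn-axial substituent in its path) with inversion to the equatorial bromide trans to the C13 ethyl group.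

**Step 13**
Reactants: 20 {[(2R,3S,5R,6S)-5-bromo-2-{(2S,3R)-2-[(tert-butyldimethylsilyl)oxy]-3-chlorohex-5-en-1-yl}-6-ethyloxan-3-yl]oxy}triethylsilane
Product: 21 (2R,3S,5R,6S)-5-bromo-2-{(2S,3R)-2-[(tert-butyldimethylsilyl)oxy]-3-chlorohex-5-en-1-yl}-6-ethyloxan-3-ol
Conditions: PPTS (cat.), MeOH/CH2Cl2, 0 °C
Reagents that add atoms: none
Why: Mild acid-catalysed methanolysis removes the triethylsilyl ether selectively, the more hindered tert-butyldimethylsilyl ether at C7 and both halides being stable to these conditions.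

**Step 14**
Reactants: 21 (2R,3S,5R,6S)-5-bromo-2-{(2S,3R)-2-[(tert-butyldimethylsilyl)oxy]-3-chlorohex-5-en-1-yl}-6-ethyloxan-3-ol
Product: 22 tert-butyl{[(2S,3R)-1-[(2R,3R,5R,6S)-5-bromo-3-chloro-6-ethyloxan-2-yl]-3-chlorohex-5-en-2-yl]oxy}dimethylsilane
Conditions: CCl4, (n-Oct)3P, toluene, 80 °C
Reagents that add atoms: tetrachloromethane, ClC(Cl)(Cl)Cl
Why: Appel-type chlorination, in which chloride displaces the equatorial alkoxyphosphonium group at C10 with inversion to the axial chloride cis to the C9 side chain; with C12–Br already equatorial, no syn-axial group hinders the incoming chloride.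

**Step 15**
Reactants: 22 tert-butyl{[(2S,3R)-1-[(2R,3R,5R,6S)-5-bromo-3-chloro-6-ethyloxan-2-yl]-3-chlorohex-5-en-2-yl]oxy}dimethylsilane
Product: 23 (2E,5R,6S)-7-[(2R,3R,5R,6S)-5-bromo-3-chloro-6-ethyloxan-2-yl]-6-[(tert-butyldimethylsilyl)oxy]-5-chlorohept-2-enal
Conditions: crotonaldehyde (10 equiv), second-generation Grubbs catalyst RuCl2(=CHPh)(H2IMes)(PCy3) (5 mol %), CH2Cl2, 40 °C
Reagents that add atoms: (E)-but-2-enal, C/C=C/C=O
Why: Olefin cross-metathesis of the terminal alkene with an excess of the electron-poor partner crotonaldehyde should give the (E)-enal under thermodynamic control.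

**Step 16**
Reactants: 23 (2E,5R,6S)-7-[(2R,3R,5R,6S)-5-bromo-3-chloro-6-ethyloxan-2-yl]-6-[(tert-butyldimethylsilyl)oxy]-5-chlorohept-2-enal
Product: 24 tert-butyl{[(2S,3R,5E)-1-[(2R,3R,5R,6S)-5-bromo-3-chloro-6-ethyloxan-2-yl]-3-chlorooct-5-en-7-yn-2-yl]oxy}dimethylsilane
Conditions: Me3SiCHN2, LiN(iPr)2 (1.2 equiv each), THF, −78 °C; 23, −78 to 0 °C; sat. NH4Cl
Reagents that add atoms: trimethylsilyldiazomethane, C[Si](C)(C)C=[N+]=[N-]
Why: Colvin rearrangement, in which lithiated trimethylsilyldiazomethane adds to the aldehyde, Peterson-type elimination gives the alkylidene carbene and a 1,2-hydride shift gives the terminal alkyne, with the (E)-olefin retained and the C7 oxygen kept silylated so that no alkoxide forms next to C6–Cl.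

**Step 17**
Reactants: 24 tert-butyl{[(2S,3R,5E)-1-[(2R,3R,5R,6S)-5-bromo-3-chloro-6-ethyloxan-2-yl]-3-chlorooct-5-en-7-yn-2-yl]oxy}dimethylsilane
Product: 25 (2S,3R,5E)-1-[(2R,3R,5R,6S)-5-bromo-3-chloro-6-ethyloxan-2-yl]-3-chlorooct-5-en-7-yn-2-ol
Conditions: HF·pyridine, pyridine/THF, 0 °C to rt
Reagents that add atoms: none
Why: Fluoride-mediated desilylation under buffered acidic conditions, so that the chlorohydrin is never exposed to base and cannot close to an epoxide.

**Step 18**
Reactants: 25 (2S,3R,5E)-1-[(2R,3R,5R,6S)-5-bromo-3-chloro-6-ethyloxan-2-yl]-3-chlorooct-5-en-7-yn-2-ol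
Product: 26 (2S,3R,5E)-1-[(2R,3R,5R,6S)-5-bromo-3-chloro-6-ethyloxan-2-yl]-3-chlorooct-5-en-7-yn-2-yl acetate
Conditions: Ac2O, pyridine, DMAP (cat.), CH2Cl2, 0 °C to rt
Reagents that add atoms: acetic anhydride, CC(=O)OC(C)=O
Why: DMAP-catalysed acetylation of the C7 alcohol proceeds with retention and completes the target.

**Compound list**

1 | (5S)-5-(hydroxymethyl)oxolan-2-one | O=C1CC[C@@H](CO)O1 | starting material
2 | (2S)-5-oxooxolane-2-carbaldehyde | O=C[C@@H]1CCC(=O)O1 | intermediate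
3 | (5S)-5-[(1S)-1-hydroxybut-3-en-1-yl]oxolan-2-one | C=CC[C@H](O)[C@@H]1CCC(=O)O1 | intermediate
4 | (5S)-5-[(1R)-1-chlorobut-3-en-1-yl]oxolan-2-one | C=CC[C@@H](Cl)[C@@H]1CCC(=O)O1 | intermediate
5 | (5S)-5-[(1R)-1-chlorobut-3-en-1-yl]-3-(trifluoroacetyl)oxolan-2-one (C3 epimers) | C=CC[C@@H](Cl)[C@@H]1CC(C(=O)C(F)(F)F)C(=O)O1 | intermediate
6 | (5S)-5-[(1R)-1-chlorobut-3-en-1-yl]-3-diazooxolan-2-one | C=CC[C@@H](Cl)[C@@H]1CC(=[N+]=[N-])C(=O)O1 | intermediate
7 | propanal | CCC=O | starting material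
8 | 3-(methoxymethoxy)prop-1-ene (allyl methoxymethyl ether) | C=CCOCOC | starting material
9 | [(2Z)-3-(methoxymethoxy)prop-2-en-1-yl]bis(isopinocampheyl)borane (isopinocampheyl groups from (−)-α-pinene) | COCO/C=C\CB([C@H]1C[C@H]2C[C@@H]([C@@H]1C)C2(C)C)[C@H]1C[C@H]2C[C@@H]([C@@H]1C)C2(C)C | intermediate
10 | (3S,4S)-4-(methoxymethoxy)hex-5-en-3-ol | CC[C@H](O)[C@@H](OCOC)C=C | intermediate
11 | (5S)-5-[(1R)-1-chlorobut-3-en-1-yl]-3-{[(3S,4S)-4-(methoxymethoxy)hex-5-en-3-yl]oxy}oxolan-2-one (both C3 epimers) | C=CC[C@@H](Cl)[C@@H]1CC(O[C@@H](CC)[C@@H](OCOC)C=C)C(=O)O1 | intermediate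
12 | (5S)-5-[(1R)-1-chlorobut-3-en-1-yl]-3-{[(3S,4S)-4-(methoxymethoxy)hex-5-en-3-yl]oxy}-2-methylideneoxolane (both C3 epimers) | C=CC[C@@H](Cl)[C@@H]1CC(O[C@@H](CC)[C@@H](OCOC)C=C)C(=C)O1 | intermediate
13 | (2S,5S,6S)-2-[(1R)-1-chlorobut-3-en-1-yl]-5-ethyl-6-(methoxymethoxy)-3,3a,5,6-tetrahydro-2H-furo[3,2-b]pyran (both C3a epimers) | C=CC[C@@H](Cl)[C@@H]1CC2O[C@@H](CC)[C@@H](OCOC)C=C2O1 | intermediate
14 | (5S,6S)-2-[(2S,3R)-3-chloro-2-hydroxyhex-5-en-1-yl]-6-ethyl-5-(methoxymethoxy)oxan-3-one (both C2 epimers) | C=CC[C@@H](Cl)[C@H](CC1O[C@@H](CC)[C@@H](OCOC)CC1=O)O | intermediate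
15 | (5S,6S)-2-{(2S,3R)-2-[(tert-butyldimethylsilyl)oxy]-3-chlorohex-5-en-1-yl}-6-ethyl-5-(methoxymethoxy)oxan-3-one (both C2 epimers) | C=CC[C@@H](Cl)[C@H](CC1O[C@@H](CC)[C@@H](OCOC)CC1=O)O[Si](C)(C)C(C)(C)C | intermediate
16 | (2R,5S,6S)-2-{(2S,3R)-2-[(tert-butyldimethylsilyl)oxy]-3-chlorohex-5-en-1-yl}-6-ethyl-5-(methoxymethoxy)oxan-3-one | C=CC[C@@H](Cl)[C@H](C[C@H]1O[C@@H](CC)[C@@H](OCOC)CC1=O)O[Si](C)(C)C(C)(C)C | intermediate
17 | (2R,5S,6S)-2-{(2S,3R)-2-[(tert-butyldimethylsilyl)oxy]-3-chlorohex-5-en-1-yl}-6-ethyl-5-hydroxyoxan-3-one | C=CC[C@@H](Cl)[C@H](C[C@H]1O[C@@H](CC)[C@@H](O)CC1=O)O[Si](C)(C)C(C)(C)C | intermediate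
18 | (2R,3S,5S,6S)-2-{(2S,3R)-2-[(tert-butyldimethylsilyl)oxy]-3-chlorohex-5-en-1-yl}-6-ethyloxane-3,5-diol | C=CC[C@@H](Cl)[C@H](C[C@H]1O[C@@H](CC)[C@@H](O)C[C@@H]1O)O[Si](C)(C)C(C)(C)C | intermediate
19 | (2S,3S,5S,6R)-6-{(2S,3R)-2-[(tert-butyldimethylsilyl)oxy]-3-chlorohex-5-en-1-yl}-2-ethyl-5-[(triethylsilyl)oxy]oxan-3-ol | C=CC[C@@H](Cl)[C@H](C[C@H]1O[C@@H](CC)[C@@H](O)C[C@@H]1O[Si](CC)(CC)CC)O[Si](C)(C)C(C)(C)C | intermediate
20 | {[(2R,3S,5R,6S)-5-bromo-2-{(2S,3R)-2-[(tert-butyldimethylsilyl)oxy]-3-chlorohex-5-en-1-yl}-6-ethyloxan-3-yl]oxy}triethylsilane | C=CC[C@@H](Cl)[C@H](C[C@H]1O[C@@H](CC)[C@H](Br)C[C@@H]1O[Si](CC)(CC)CC)O[Si](C)(C)C(C)(C)C | intermediate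
21 | (2R,3S,5R,6S)-5-bromo-2-{(2S,3R)-2-[(tert-butyldimethylsilyl)oxy]-3-chlorohex-5-en-1-yl}-6-ethyloxan-3-ol | C=CC[C@@H](Cl)[C@H](C[C@H]1O[C@@H](CC)[C@H](Br)C[C@@H]1O)O[Si](C)(C)C(C)(C)C | intermediate
22 | tert-butyl{[(2S,3R)-1-[(2R,3R,5R,6S)-5-bromo-3-chloro-6-ethyloxan-2-yl]-3-chlorohex-5-en-2-yl]oxy}dimethylsilane | C=CC[C@@H](Cl)[C@H](C[C@H]1O[C@@H](CC)[C@H](Br)C[C@H]1Cl)O[Si](C)(C)C(C)(C)C | intermediate
23 | (2E,5R,6S)-7-[(2R,3R,5R,6S)-5-bromo-3-chloro-6-ethyloxan-2-yl]-6-[(tert-butyldimethylsilyl)oxy]-5-chlorohept-2-enal | O=C/C=C/C[C@@H](Cl)[C@H](C[C@H]1O[C@@H](CC)[C@H](Br)C[C@H]1Cl)O[Si](C)(C)C(C)(C)C | intermediate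
24 | tert-butyl{[(2S,3R,5E)-1-[(2R,3R,5R,6S)-5-bromo-3-chloro-6-ethyloxan-2-yl]-3-chlorooct-5-en-7-yn-2-yl]oxy}dimethylsilane | C#C/C=C/C[C@@H](Cl)[C@H](C[C@H]1O[C@@H](CC)[C@H](Br)C[C@H]1Cl)O[Si](C)(C)C(C)(C)C | intermediate
25 | (2S,3R,5E)-1-[(2R,3R,5R,6S)-5-bromo-3-chloro-6-ethyloxan-2-yl]-3-chlorooct-5-en-7-yn-2-ol | C#C/C=C/C[C@@H](Cl)[C@H](C[C@H]1O[C@@H](CC)[C@H](Br)C[C@H]1Cl)O | intermediate
26 | (2S,3R,5E)-1-[(2R,3R,5R,6S)-5-bromo-3-chloro-6-ethyloxan-2-yl]-3-chlorooct-5-en-7-yn-2-yl acetate | C#C/C=C/C[C@@H](Cl)[C@H](C[C@H]1O[C@@H](CC)[C@H](Br)C[C@H]1Cl)OC(C)=O | target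

**Totals**

Total step count: 18. Longest linear sequence: 17 steps (steps 1 to 3 and 5 to 18; step 4 makes the second fragment).

**Steps most likely to fail, each with a fallback**

Step 5. The rhodium carbenoid may undergo a 1,2-hydride shift to the butenolide faster than it is captured by the hindered secondary alcohol. The fallback sets out from 4 and 10 and comes back at 11. Lactone 4 is enolized with LiN(SiMe3)2 and oxidized with 2-(phenylsulfonyl)-3-phenyloxaziridine to (5S)-5-[(1R)-1-chlorobut-3-en-1-yl]-3-hydroxyoxolan-2-one F1. This is converted with Tf2O and pyridine into the triflate (5S)-5-[(1R)-1-chlorobut-3-en-1-yl]-2-oxooxolan-3-yl trifluoromethanesulfonate F2. The sodium alkoxide of 10 (NaH, THF, −40 °C) then displaces the triflate in a Williamson SN2 etherification to give 11. The configuration at C9 is again unimportant because of step 8.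

Step 7. The exocyclic enol ether may isomerize into the ring (to the 5-methyl-2,3-dihydrofuran), or the ruthenium alkylidene may stall at the hindered allylic ether, so that no ring closure occurs. The fallback sets out from 11 (step 6 is skipped) and comes back at 13, which is hydrolysed to 14 as before. Lactone 11 is treated with the reduced titanium ethylidene reagent made from TiCl4, Zn, PbCl2 (cat.), TMEDA and CH3CHBr2 in THF. The titanium alkylidene formed at the C11 vinyl group olefinates the lactone carbonyl intramolecularly (olefinic ester cyclization, a carbonyl–olefin metathesis), which forms the same C10=C11 bond. This fallback makes no new compound (F0).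

Step 11. Discrimination between the equatorial C10 and the axial C12 hydroxyl may be poor, leading to bis-silylation or the wrong regioisomer. The fallback sets out from 17 and comes back at 19. Evans–Tishchenko reduction of 17 (4-nitrobenzaldehyde, SmI2 (cat.), THF, −10 °C) should deliver hydride from the C12 hemiacetal to C10 and leave C12 acylated, giving (2S,3S,5S,6R)-6-{(2S,3R)-2-[(tert-butyldimethylsilyl)oxy]-3-chlorohex-5-en-1-yl}-2-ethyl-5-hydroxyoxan-3-yl 4-nitrobenzoate F3. Silylation of the only free hydroxyl (TESOTf, 2,6-lutidine, −78 °C) gives (2S,3S,5S,6R)-6-{(2S,3R)-2-[(tert-butyldimethylsilyl)oxy]-3-chlorohex-5-en-1-yl}-2-ethyl-5-[(triethylsilyl)oxy]oxan-3-yl 4-nitrobenzoate F4. Methanolysis of the activated ester (K2CO3, MeOH, 0 °C) then gives 19.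

**Further compounds**

F1 | step 5 | (5S)-5-[(1R)-1-chlorobut-3-en-1-yl]-3-hydroxyoxolan-2-one | C=CC[C@@H](Cl)[C@@H]1CC(O)C(=O)O1
F2 | step 5 | (5S)-5-[(1R)-1-chlorobut-3-en-1-yl]-2-oxooxolan-3-yl trifluoromethanesulfonate | C=CC[C@@H](Cl)[C@@H]1CC(OS(=O)(=O)C(F)(F)F)C(=O)O1
F0 | step 7 | none | none
F3 | step 11 | (2S,3S,5S,6R)-6-{(2S,3R)-2-[(tert-butyldimethylsilyl)oxy]-3-chlorohex-5-en-1-yl}-2-ethyl-5-hydroxyoxan-3-yl 4-nitrobenzoate | C=CC[C@@H](Cl)[C@H](C[C@H]1O[C@@H](CC)[C@@H](OC(=O)c2ccc(cc2)[N+](=O)[O-])C[C@@H]1O)O[Si](C)(C)C(C)(C)C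
F4 | step 11 | (2S,3S,5S,6R)-6-{(2S,3R)-2-[(tert-butyldimethylsilyl)oxy]-3-chlorohex-5-en-1-yl}-2-ethyl-5-[(triethylsilyl)oxy]oxan-3-yl 4-nitrobenzoate | C=CC[C@@H](Cl)[C@H](C[C@H]1O[C@@H](CC)[C@@H](OC(=O)c2ccc(cc2)[N+](=O)[O-])C[C@@H]1O[Si](CC)(CC)CC)O[Si](C)(C)C(C)(C)C
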